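**Retrosynthetic overview**
1. Target 25 ⇐ methoxy-γ-pyrone 24 by [4+2] addition of singlet oxygen to the cyclohexadiene, anti to the cyclobutane (peroxide bridge formed last).
2. Pyrone of 24 ⇐ triketide 22 ⇐ aldol union of the bicyclic neopentyl aldehyde 18 with the γ-dianion of methyl 2-methyl-3-oxopentanoate 19 (the fragment-joining C–C bond), then oxidation, lactonisation and O-methylation.
3. Aldehyde 18 ⇐ N-acyl camphorsultam 16 ⇐ thermal 8π-conrotatory/6π-disrotatory cascade of an E,Z,Z,E-tetraenoyl sultam (cyclobutane and cyclohexadiene formed in one operation; the auxiliary makes the two antipodal cores separable diastereomers).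
4. Tetraene ⇐ Stille coupling of Z-iododienoyl sultam 9 (from propargyl alcohol) with Z,E-dienylstannane 13 (from tiglic aldehyde).
5. Ring order: cyclooctatriene (transient) → cyclobutane/cyclohexadiene → pyrone → 1,2-dioxane bridge.

Assumption: the sense and level of induction by the sultam in the 8π closure cannot be predicted with confidence, so the route is written for the sultam enantiomer that delivers the drawn core, and the required diastereomer 16 is isolated by chromatography/crystallisation with its configuration confirmed by X-ray.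

**Step 1**
Reactants: 1 prop-2-yn-1-ol (propargyl alcohol)
Product: 3 (Z)-3-iodo-2-methylprop-2-en-1-ol, via vinylmagnesium alkoxide 2 (not isolated)
Conditions: MeMgBr (3 equiv), CuI (10 mol %), Et2O, −10 °C → rt; then I2, Et2O, −10 °C → rt; aq. NH4Cl
Reagents that add atoms: methylmagnesium bromide C[Mg]Br; iodine II
Why: Copper-catalysed anti-carbomagnesiation of the propargylic alkoxide gives a chelated (Z)-vinyl Grignard that is iodinated with retention, fixing the Z trisubstituted alkene that becomes the 4Z bond of the tetraene.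

**Step 2**
Reactants: 3 (Z)-3-iodo-2-methylprop-2-en-1-ol
Product: 5 ethyl (2E,4Z)-5-iodo-2,4-dimethylpenta-2,4-dienoate, via (Z)-3-iodo-2-methylprop-2-enal 4 (not isolated)
Conditions: activated MnO2 (15 equiv), Ph3P=C(Me)CO2Et (1.5 equiv), CH2Cl2, rt, dark
Reagents that add atoms: ethyl 2-(triphenylphosphoranylidene)propanoate CCOC(=O)C(C)=P(c1ccccc1)(c1ccccc1)c1ccccc1
Why: Tandem allylic oxidation/Wittig olefination traps the isomerisation-prone (Z)-β-iodoenal in situ with the stabilised ylide, which gives the E-trisubstituted enoate.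

**Step 3**
Reactants: 5 ethyl (2E,4Z)-5-iodo-2,4-dimethylpenta-2,4-dienoate
Product: 6 (2E,4Z)-5-iodo-2,4-dimethylpenta-2,4-dienoic acid
Conditions: LiOH·H2O (3 equiv), THF/MeOH/H2O 3:1:1, 0 °C → rt; 1 M HCl to pH 3
Reagents that add atoms: lithium hydroxide [Li+].[OH-]
Why: Mild saponification at or below room temperature cleaves the ester while leaving the vinyl iodide and both alkene geometries intact.

**Step 4**
Reactants: 6 (2E,4Z)-5-iodo-2,4-dimethylpenta-2,4-dienoic acid; 7 bornane-10,2-sultam (enantiomer giving the (1R,6R,7S,8R) bicycle in step 7)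
Product: 9 N-[(2E,4Z)-5-iodo-2,4-dimethylpenta-2,4-dienoyl]bornane-10,2-sultam, via acid chloride 8 (not isolated)
Conditions: (COCl)2, cat. DMF, CH2Cl2, 0 °C → rt; evaporate; then 7, Et3N, DMAP (cat.), CH2Cl2, 0 °C → rt
Reagents that add atoms: none
Why: Acid chloride formation followed by DMAP-catalysed N-acylation of the acidic sultam N–H places the chiral auxiliary on the carbonyl attached to the carbon that becomes the quaternary C7.

**Step 5**
Reactants: 10 (E)-2-methylbut-2-enal (tiglic aldehyde)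
Product: 11 (2Z,4E)-2-iodo-4-methylhexa-2,4-diene
Conditions: EtPPh3I, n-BuLi, THF, rt; I2, −78 °C; NaHMDS, −20 °C; then 10, −78 → −20 °C
Reagents that add atoms: ethyltriphenylphosphonium iodide CC[P+](c1ccccc1)(c1ccccc1)c1ccccc1.[I-]; iodine II
Why: Stork–Zhao–Wittig olefination with the α-iodo ylide gives the (Z)-α-methyl vinyl iodide (iodine cis to the alkenyl chain) under kinetic control and leaves the E-tiglyl alkene unchanged.

**Step 6**
Reactants: 11 (2Z,4E)-2-iodo-4-methylhexa-2,4-diene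
Product: 13 trimethyl[(2Z,4E)-4-methylhexa-2,4-dien-2-yl]stannane, via dienyllithium 12 (not isolated)
Conditions: t-BuLi (2.1 equiv), Et2O, −78 °C; Me3SnCl, −78 °C → rt
Reagents that add atoms: chlorotrimethylstannane C[Sn](C)(C)Cl
Why: Lithium–iodine exchange and stannylation both proceed with retention of alkene geometry, giving the nucleophilic Stille partner.

**Step 7**
Reactants: 9 N-[(2E,4Z)-5-iodo-2,4-dimethylpenta-2,4-dienoyl]bornane-10,2-sultam; 13 trimethyl[(2Z,4E)-4-methylhexa-2,4-dien-2-yl]stannane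
Product: 16 N-{[(1R,6R,7S,8R)-1,3,5,7,8-pentamethylbicyclo[4.2.0]octa-2,4-dien-7-yl]carbonyl}bornane-10,2-sultam, via E,Z,Z,E-tetraene 14 (not isolated), via cyclooctatriene 15 (not isolated)
Conditions: Pd(PPh3)4 (10 mol %), CuI (20 mol %), CsF (2 equiv), DMF, rt → 40 °C, dark; SiO2 chromatography, then recrystallisation
Reagents that add atoms: none
Why: Copper/fluoride-accelerated Stille coupling gives the E,Z,Z,E-tetraene, whose thermal 8π conrotatory closure sets C7/C8 (the two methyls cis) and whose 6π disrotatory closure sets the cis ring fusion C1/C6 with H rather than CH3 endo at C8 and hence the acyl group endo, while the sultam biases the helical sense of the 8π step and makes the two antipodal bicycles separable diastereomers so that the (1R,6R,7S,8R) isomer is isolated.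

**Step 8**
Reactants: 16 N-{[(1R,6R,7S,8R)-1,3,5,7,8-pentamethylbicyclo[4.2.0]octa-2,4-dien-7-yl]carbonyl}bornane-10,2-sultam
Product: 17 [(1R,6R,7S,8R)-1,3,5,7,8-pentamethylbicyclo[4.2.0]octa-2,4-dien-7-yl]methanol
Conditions: LiAlH4 (3 equiv), THF, 0 °C → rt; Fieser work-up
Reagents that add atoms: none
Why: Hydride reduction cleaves the hindered N-acyl sultam to the neopentyl alcohol without touching the diene or any stereocentre, and the auxiliary is recovered.

**Step 9**
Reactants: 17 [(1R,6R,7S,8R)-1,3,5,7,8-pentamethylbicyclo[4.2.0]octa-2,4-dien-7-yl]methanol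
Product: 18 (1R,6R,7S,8R)-1,3,5,7,8-pentamethylbicyclo[4.2.0]octa-2,4-diene-7-carbaldehyde
Conditions: Dess–Martin periodinane (1.3 equiv), CH2Cl2, 0 °C → rt
Reagents that add atoms: none
Why: Dess–Martin oxidation gives the non-enolisable aldehyde under near-neutral conditions that spare the diene.

**Step 10**
Reactants: 18 (1R,6R,7S,8R)-1,3,5,7,8-pentamethylbicyclo[4.2.0]octa-2,4-diene-7-carbaldehyde; 19 methyl 2-methyl-3-oxopentanoate
Product: 21 methyl 5-hydroxy-2,4-dimethyl-3-oxo-5-[(1R,6R,7S,8R)-1,3,5,7,8-pentamethylbicyclo[4.2.0]octa-2,4-dien-7-yl]pentanoate (mixture of diastereomers at C2/C4/C5), via dilithium dienolate 20 (not isolated)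
Conditions: 19 (2 equiv), LDA (4.2 equiv), THF, −78 → 0 °C; then 18, −78 °C; AcOH/THF quench at −78 °C
Reagents that add atoms: none
Why: Intermolecular aldol addition of the β-keto ester dianion (Weiler type) through its more nucleophilic γ-carbon to the non-enolisable aldehyde forms the bond that links the bicyclic core to the pyrone carbons, and the new carbinol and methine centres are erased later so their configuration is irrelevant.

**Step 11**
Reactants: 21 methyl 5-hydroxy-2,4-dimethyl-3-oxo-5-[(1R,6R,7S,8R)-1,3,5,7,8-pentamethylbicyclo[4.2.0]octa-2,4-dien-7-yl]pentanoate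
Product: 22 methyl 2,4-dimethyl-3,5-dioxo-5-[(1R,6R,7S,8R)-1,3,5,7,8-pentamethylbicyclo[4.2.0]octa-2,4-dien-7-yl]pentanoate
Conditions: Dess–Martin periodinane (1.5 equiv), CH2Cl2, rt
Reagents that add atoms: none
Why: Dess–Martin oxidation converts the β-hydroxy ketone into the β,δ-diketo ester without retro-aldol cleavage.

**Step 12**
Reactants: 22 methyl 2,4-dimethyl-3,5-dioxo-5-[(1R,6R,7S,8R)-1,3,5,7,8-pentamethylbicyclo[4.2.0]octa-2,4-dien-7-yl]pentanoate
Product: 23 4-hydroxy-3,5-dimethyl-6-[(1R,6R,7S,8R)-1,3,5,7,8-pentamethylbicyclo[4.2.0]octa-2,4-dien-7-yl]-2H-pyran-2-one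
Conditions: DBU (2 equiv), toluene, rt; cold 1 M HCl wash
Reagents that add atoms: none
Why: DBU-mediated enolisation of the C5 ketone and intramolecular O-acylation (lactonisation) gives the 4-hydroxy-2-pyrone at room temperature, below the threshold for electrocyclic ring opening of the bicycle.

**Step 13**
Reactants: 23 4-hydroxy-3,5-dimethyl-6-[(1R,6R,7S,8R)-1,3,5,7,8-pentamethylbicyclo[4.2.0]octa-2,4-dien-7-yl]-2H-pyran-2-one
Product: 24 2-methoxy-3,5-dimethyl-6-[(1R,6R,7S,8R)-1,3,5,7,8-pentamethylbicyclo[4.2.0]octa-2,4-dien-7-yl]-4H-pyran-4-one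
Conditions: MeOTf (2 equiv), CH2Cl2, rt; sat. aq. NaHCO3
Reagents that add atoms: methyl trifluoromethanesulfonate COS(=O)(=O)C(F)(F)F
Why: The hard alkylating agent methylates the neutral hydroxypyrone at the lactone carbonyl oxygen to give a 4-hydroxy-2-methoxypyrylium salt that is deprotonated on bicarbonate work-up to the α-methoxy-γ-pyrone, with the acid held on the pyrone so the diene is spared.

**Step 14**
Reactants: 24 2-methoxy-3,5-dimethyl-6-[(1R,6R,7S,8R)-1,3,5,7,8-pentamethylbicyclo[4.2.0]octa-2,4-dien-7-yl]-4H-pyran-4-one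
Product: 25 2-methoxy-3,5-dimethyl-6-[(1S,2R,3S,4R,5R,6R)-1,3,4,5,10-pentamethyl-7,8-dioxatricyclo[4.2.2.0^2,5]dec-9-en-3-yl]-4H-pyran-4-one
Conditions: O2, methylene blue (2 mol %), CH2Cl2, visible light, 0 °C
Reagents that add atoms: dioxygen O=O
Why: [4+2] cycloaddition of singlet oxygen to the s-cis cyclohexadiene occurs from the convex face anti to the cyclobutane (the face carrying only the angular CH3 and H), setting the two peroxide-bearing carbons as (1S,6R), and is faster than ene reaction or attack on the pyrone.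

**Compound list**
1 | prop-2-yn-1-ol | C#CCO | starting material
2 | (Z)-[3-(bromomagnesiooxy)-2-methylprop-1-en-1-yl]magnesium bromide | Br[Mg]OC/C(C)=C\[Mg]Br | intermediate
3 | (Z)-3-iodo-2-methylprop-2-en-1-ol | OC/C(C)=C\I | intermediate
4 | (Z)-3-iodo-2-methylprop-2-enal | O=C/C(C)=C\I | intermediate
5 | ethyl (2E,4Z)-5-iodo-2,4-dimethylpenta-2,4-dienoate | CCOC(=O)/C(C)=C/C(C)=C\I | intermediate
6 | (2E,4Z)-5-iodo-2,4-dimethylpenta-2,4-dienoic acid | OC(=O)/C(C)=C/C(C)=C\I | intermediate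
7 | bornane-10,2-sultam (camphorsultam; one enantiomer, drawn without its stereodescriptors here and in 9 and 14–16) | CC1(C)C2CCC13CS(=O)(=O)NC3C2 | starting material
8 | (2E,4Z)-5-iodo-2,4-dimethylpenta-2,4-dienoyl chloride | ClC(=O)/C(C)=C/C(C)=C\I | intermediate
9 | N-[(2E,4Z)-5-iodo-2,4-dimethylpenta-2,4-dienoyl]bornane-10,2-sultam | CC1(C)C2CCC13CS(=O)(=O)N(C(=O)/C(C)=C/C(C)=C\I)C3C2 | intermediate
10 | (E)-2-methylbut-2-enal (tiglic aldehyde) | C/C=C(\C)C=O | starting material
11 | (2Z,4E)-2-iodo-4-methylhexa-2,4-diene | C/C=C(\C)/C=C(\I)C | intermediate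
12 | (2E,4E)-4-methylhexa-2,4-dien-2-yllithium (Li cis to C4; geometry of 11 retained, descriptor changes because Li ranks below CH3) | C/C=C(\C)/C=C(\[Li])C | intermediate
13 | trimethyl[(2Z,4E)-4-methylhexa-2,4-dien-2-yl]stannane | C/C=C(\C)/C=C(\[Sn](C)(C)C)C | intermediate
14 | N-[(2E,4Z,6Z,8E)-2,4,6,8-tetramethyldeca-2,4,6,8-tetraenoyl]bornane-10,2-sultam | CC1(C)C2CCC13CS(=O)(=O)N(C(=O)/C(C)=C/C(C)=C\C(C)=C/C(C)=C/C)C3C2 | intermediate
15 | N-{[(1R,8R)-1,3,5,7,8-pentamethylcycloocta-2,4,6-trien-1-yl]carbonyl}bornane-10,2-sultam (1-CH3 and 8-CH3 cis) | CC1(C)C2CCC13CS(=O)(=O)N(C(=O)[C@]4(C)/C=C(C)\C=C(C)/C=C(C)\[C@H]4C)C3C2 | intermediate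
16 | N-{[(1R,6R,7S,8R)-1,3,5,7,8-pentamethylbicyclo[4.2.0]octa-2,4-dien-7-yl]carbonyl}bornane-10,2-sultam (cis-fused; 1-, 7-, 8-CH3 and 6-H on the convex face, acyl endo) | CC1(C)C2CCC13CS(=O)(=O)N(C(=O)[C@@]4(C)[C@H](C)[C@@]5(C)C=C(C)C=C(C)[C@@H]45)C3C2 | intermediate
17 | [(1R,6R,7S,8R)-1,3,5,7,8-pentamethylbicyclo[4.2.0]octa-2,4-dien-7-yl]methanol | OC[C@@]1(C)[C@H](C)[C@@]2(C)C=C(C)C=C(C)[C@@H]12 | intermediate
18 | (1R,6R,7S,8R)-1,3,5,7,8-pentamethylbicyclo[4.2.0]octa-2,4-diene-7-carbaldehyde | O=C[C@@]1(C)[C@H](C)[C@@]2(C)C=C(C)C=C(C)[C@@H]12 | intermediate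
19 | methyl 2-methyl-3-oxopentanoate (racemic) | CCC(=O)C(C)C(=O)OC | starting material
20 | dilithium 1-methoxy-2-methylpenta-1,3-diene-1,3-diolate (dianion of 19; enolate geometry not defined) | CC=C(O[Li])C(C)=C(OC)O[Li] | intermediate
21 | methyl 5-hydroxy-2,4-dimethyl-3-oxo-5-[(1R,6R,7S,8R)-1,3,5,7,8-pentamethylbicyclo[4.2.0]octa-2,4-dien-7-yl]pentanoate (diastereomer mixture at C2/C4/C5) | COC(=O)C(C)C(=O)C(C)C(O)[C@@]1(C)[C@H](C)[C@@]2(C)C=C(C)C=C(C)[C@@H]12 | intermediate
22 | methyl 2,4-dimethyl-3,5-dioxo-5-[(1R,6R,7S,8R)-1,3,5,7,8-pentamethylbicyclo[4.2.0]octa-2,4-dien-7-yl]pentanoate (C2/C4 epimers and enol forms) | COC(=O)C(C)C(=O)C(C)C(=O)[C@@]1(C)[C@H](C)[C@@]2(C)C=C(C)C=C(C)[C@@H]12 | intermediate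
23 | 4-hydroxy-3,5-dimethyl-6-[(1R,6R,7S,8R)-1,3,5,7,8-pentamethylbicyclo[4.2.0]octa-2,4-dien-7-yl]-2H-pyran-2-one | O=c1oc([C@@]2(C)[C@H](C)[C@@]3(C)C=C(C)C=C(C)[C@@H]23)c(C)c(O)c1C | intermediate
24 | 2-methoxy-3,5-dimethyl-6-[(1R,6R,7S,8R)-1,3,5,7,8-pentamethylbicyclo[4.2.0]octa-2,4-dien-7-yl]-4H-pyran-4-one | COc1oc([C@@]2(C)[C@H](C)[C@@]3(C)C=C(C)C=C(C)[C@@H]23)c(C)c(=O)c1C | intermediate
25 | 2-methoxy-3,5-dimethyl-6-[(1S,2R,3S,4R,5R,6R)-1,3,4,5,10-pentamethyl-7,8-dioxatricyclo[4.2.2.0^2,5]dec-9-en-3-yl]-4H-pyran-4-one | COc1oc([C@@]2(C)[C@H](C)[C@@]3(C)[C@@H]4OO[C@@](C)(C=C4C)[C@@H]23)c(C)c(=O)c1C | target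

**Totals**
Total step count: 14.
Longest linear sequence: 12 steps (1 → 3 → 5 → 6 → 9 → 16 → 17 → 18 → 21 → 22 → 23 → 24 → 25); the stannane branch (10 → 11 → 13) is 2 steps.

**Three steps most likely to fail, with fallbacks**

Step 7 (auxiliary-bearing Stille/8π–6π cascade: poor induction, poor diastereomer separation, or the bulky sultam disfavouring the endo-acyl closure). The fallback sets out from ester 5 (with stannane 13) and comes back at 17. Ester 5 and 13 are coupled under the same Stille conditions, and the achiral tetraene ester cyclises to racemic ethyl (1R*,6R*,7S*,8R*)-1,3,5,7,8-pentamethylbicyclo[4.2.0]octa-2,4-diene-7-carboxylate F1. DIBAL-H reduction (CH2Cl2, −78 °C) gives the racemic [1,3,5,7,8-pentamethylbicyclo[4.2.0]octa-2,4-dien-7-yl]methanol F2. Esterification with (S)-2-methoxy-2-phenylacetic acid (DCC, DMAP) gives two diastereomeric esters, which are separated by chromatography or crystallisation (preparative chiral SFC of F2 is the direct alternative); the wanted one is [(1R,6R,7S,8R)-1,3,5,7,8-pentamethylbicyclo[4.2.0]octa-2,4-dien-7-yl]methyl (S)-2-methoxy-2-phenylacetate F3. Methanolysis (K2CO3, MeOH) releases 17.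

Step 10 (dianion aldol on a neopentyl, α-quaternary aldehyde: low conversion or retro-aldol). The fallback sets out from 16 and comes back at 22, replacing the reversible aldol by an irreversible Claisen-type acylation. LiOH/H2O2 (THF/H2O) cleaves the auxiliary to (1R,6R,7S,8R)-1,3,5,7,8-pentamethylbicyclo[4.2.0]octa-2,4-diene-7-carboxylic acid F4, with recovery of 7. (COCl)2/cat. DMF gives (1R,6R,7S,8R)-1,3,5,7,8-pentamethylbicyclo[4.2.0]octa-2,4-diene-7-carbonyl chloride F5. C-acylation of excess dianion 20 (3 equiv, THF, −78 °C) with F5 gives triketide 22 directly, without passing through 17, 18 and 21.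

Step 13 (regioselectivity of O-methylation, α-methoxy-γ-pyrone versus γ-methoxy-α-pyrone, and acid sensitivity of the diene). The fallback sets out from 22 and comes back at 24 with no new compound (F0). Triketide 22 is cyclodehydrated with Ph3P/CCl4 in THF at rt (Appel-type activation of the C5 enol oxygen, attack by the ester carbonyl oxygen, loss of Ph3PO). The ester methoxy group is kept, so the 2-methoxy-4-pyrone 24 forms by construction and steps 12 and 13 are bypassed.

**Further compounds**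
F1 | step 7 | racemic ethyl (1R*,6R*,7S*,8R*)-1,3,5,7,8-pentamethylbicyclo[4.2.0]octa-2,4-diene-7-carboxylate | CCOC(=O)[C@@]1(C)[C@H](C)[C@@]2(C)C=C(C)C=C(C)[C@@H]12.CCOC(=O)[C@]1(C)[C@@H](C)[C@]2(C)C=C(C)C=C(C)[C@H]12
F2 | step 7 | racemic [(1R*,6R*,7S*,8R*)-1,3,5,7,8-pentamethylbicyclo[4.2.0]octa-2,4-dien-7-yl]methanol | OC[C@@]1(C)[C@H](C)[C@@]2(C)C=C(C)C=C(C)[C@@H]12.OC[C@]1(C)[C@@H](C)[C@]2(C)C=C(C)C=C(C)[C@H]12
F3 | step 7 | [(1R,6R,7S,8R)-1,3,5,7,8-pentamethylbicyclo[4.2.0]octa-2,4-dien-7-yl]methyl (S)-2-methoxy-2-phenylacetate | CO[C@H](C(=O)OC[C@@]1(C)[C@H](C)[C@@]2(C)C=C(C)C=C(C)[C@@H]12)c1ccccc1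
F4 | step 10 | (1R,6R,7S,8R)-1,3,5,7,8-pentamethylbicyclo[4.2.0]octa-2,4-diene-7-carboxylic acid | OC(=O)[C@@]1(C)[C@H](C)[C@@]2(C)C=C(C)C=C(C)[C@@H]12
F5 | step 10 | (1R,6R,7S,8R)-1,3,5,7,8-pentamethylbicyclo[4.2.0]octa-2,4-diene-7-carbonyl chloride | ClC(=O)[C@@]1(C)[C@H](C)[C@@]2(C)C=C(C)C=C(C)[C@@H]12
F0 | step 13 | none | none
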